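I decided to count reagent, not hours. The north-west flask had been followed up to its last reading, and I had to say what it would hold at 40 h and whether heat, waiting or taking out target would pay.

| setting | north-west | south-west | flask |
|---|---|---|---|
| substrate | 1.8 M | 1.8 M | 1.8 M |
| reagent | 0.70 equiv | 0.70 equiv | 0.700 equiv |
| initiator | 5 mol% | 5 mol% | 5 mol% |
| temperature | 110 °C | 105 °C | 110 °C |
| remark | the very flask that is asked about, followed so far | run made earlier |  |
| time |  |  | 40 h |

| run | time / h | target / % | substrate / % |
|---|---|---|---|
| north-west | 5.00 | 48.3 | 54.0 |
| north-west | 10.0 | 63.4 | 36.1 |
| north-west | 15.0 | 67.2 | 30.4 |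
| north-west | 20.0 | 68.9 | 28.1 |
| north-west | 25.0 | 68.8 | 26.3 |
| south-west | 5.00 | 39.7 | 59.6 |
| south-west | 10.0 | 57.7 | 42.4 |
| south-west | 15.0 | 63.8 | 36.1 |
| south-west | 20.0 | 67.1 | 31.5 |
| south-west | 25.0 | 67.0 | 29.9 |

(standard deviation of a reading: 1 percentage point)

- green: at 40 h raise the temperature by 10 K, then wait 3.0 d
- amber: change nothing and wait 3.0 d more
- violet: at 40 h take out 90% of the target then present, then wait 3.0 d

- removed target is counted in

- target, in percent of the substrate first charged, at 40 h
- what to do for the largest gain in target; "none" if nothing gains more than 2 percentage points (green / amber / violet / none)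
- target present, with what was taken out counted in, in percent of the substrate first charged, after green
- target present, with what was taken out counted in, in percent of the substrate first charged, after violet

I built the flask up one process at a time. First I took the main step by itself. One reagent gives one target, so the rate of target made over the rate of reagent used is one, and time drops out. While reagent is the limiting reagent, target cannot pass 70.0% of the substrate charged: this is the reagent ceiling, the equivalents of reagent written as a percentage of the substrate.

Then I added a loss of substrate. At 25.0 h in the north-west flask, substrate and target came to 95.1%, so some substrate had gone elsewhere. If that path takes no reagent, the ceiling stays where it was, and the substrate in that flask read 26.3% at that time.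

Last I allowed for a slow loss of target. The north-west flask read 68.9% at 20.0 h and 68.8% at 25.0 h, a difference inside the scatter of 1 percentage point, so these readings could not tell a small rise or fall from no change. The ceiling minus the last target reading of that flask was 1.2 points, a figure that carries the scatter of the reading and is less than the margin of 2 points. So I put the target at 40 h between 68.8% and 70.0%, and I expected no option to pay.

The forecast gave 69.3% at 40 h, 69% after green, 69.7% after violet, and none as the choice. In its words: “With reagent gone, heat, time or removing target can add at most about 1 point.”

The simulated flask gave 69.4% at 40 h, 66.1% after green, 69.3% after violet, and none as the choice. The gains were −3.3 points for green, −1.2 points for amber and −0.079 points for violet.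

    2 second chain carrier → ended chains (k = 3.00 × 10⁶ /M/s, Ea = 28.0 kJ/mol)
    reagent + first chain carrier → target + second chain carrier (k = 260 /M/s, Ea = 53.0 kJ/mol)
    initiator → 2 initiating radical (k = 4.71 × 10⁻⁶ /s, Ea = 123 kJ/mol)
    target → over-reaction product (k = 6.73 × 10⁻⁸ /s, Ea = 130 kJ/mol)
    first chain carrier → ended carrier (k = 3.04 /s, Ea = 95.0 kJ/mol)
    substrate + initiating radical → capped initiator + first chain carrier (k = 6290 /M/s, Ea = 33.0 kJ/mol)
    substrate + second chain carrier → by-product + first chain carrier (k = 324 /M/s, Ea = 41.0 kJ/mol)
    (constants at 110 °C)

The target stood 0.60 points under the ceiling. The half-life of target by over-reaction, 120 d at 3.06 h, was far longer than the 40 h of the run, and 0.060% of the charged reagent remained at 40.0 h. A run with 0.649 equiv or 0.750 equiv of reagent moved the target at 40 h by 5 points, and a charge off by that much is what it would take for the forecast's value at 40 h to fail.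

For the neighbour flask with 0.280 equiv of reagent, the same count gives a ceiling of 28.0%. Its computed target at 40 h was 27.7%, with 67.1% of the substrate still there.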